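**Plan**
- Retrosynthesis: (i) the two phenols are masked as methyl ethers. (ii) C4–C4a and O1–C8a are cut together. This takes the benzene carbons C4a and C8a out of the pyranone and leaves the four-membered ring O1–C2–C3–C4 (an oxetan-2-one) beside 2-fluoro-1,4-dimethoxybenzene. (iii) C2–C3 and O1–C4 of the lactone are cut to (Z)-octadec-13-enal and ketene.
- Forward: the benzene ring and the whole C17 (Z)-alkenyl chain are bought. The β-lactone ring is made first, is then enlarged from four to six members onto the arene, and the hydroquinone is unmasked last.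
- Enabling feature, lactone part: O1–C2–C3–C4(=O) is a β-hydroxy-acid unit, so it can exist as a strained acyl donor that carries its own alkoxide.
- Enabling feature, arene part: C4a and C8a are neighbours on the benzene ring, each next to an oxygen-bearing carbon (C5, C8). With F on C8a, the C4a–H lies between F and OMe and is the one lithiated. The C4 ketone formed there then activates C8a–F for attack by O1.
- Stereochemistry: C2 (R) comes from a catalyst-controlled Si-face [2+2] in step 1 and persists because the C2–O1 bond is never broken. The Z-alkene comes with the aldehyde and meets no strong Lewis acid, hydrogenation or radical step.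

Key step: step 2

Assumption: (Z)-octadec-13-enal is taken as purchasable, since it is traded as a moth pheromone component; 2-fluoro-1,4-dimethoxybenzene is a catalogue compound.

**Step 1**
Reactants: 1 (Z)-octadec-13-enal
Product: 2 (R)-4-[(Z)-heptadec-12-en-1-yl]oxetan-2-one
Conditions: AcBr (2 equiv), i-Pr2NEt (1.7 equiv), chiral valine-derived Al(III)–bis(triflamide)triamine catalyst (10 mol %, antipode for Si-face attack), CH2Cl2, −50 °C
Reagents that add atoms: acetyl bromide, CC(=O)Br
Why: Catalytic asymmetric acyl halide–aldehyde cyclocondensation (formal ketene–aldehyde [2+2]), well precedented for unbranched aliphatic aldehydes: ketene released from AcBr by the amine adds to the aldehyde bound to the chiral Al centre, whose ligand leaves only the Si face open and so sets C2 as (R), while the remote Z-alkene is a spectator.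

**Step 2**
Reactants: 2 (R)-4-[(Z)-heptadec-12-en-1-yl]oxetan-2-one; 3 2-fluoro-1,4-dimethoxybenzene
Product: 6 (R)-2-[(Z)-heptadec-12-en-1-yl]-5,8-dimethoxychroman-4-one, via aryllithium 4 (not isolated), via lithium aldolate 5 (not isolated)
Conditions: 3 (1.1 equiv), n-BuLi (1.05 equiv), THF, −78 °C; 2 in THF, −78 °C; DMPU (4 equiv), −78 → 25 °C; aq NH4Cl
Reagents that add atoms: none
Why: Proposed new method: directed ortho-lithiation takes the one C–H of 3 that lies between F and OMe, the hard aryllithium 4 adds to the strained lactone carbonyl of 2, the tetrahedral adduct collapses by acyl–oxygen scission to the lithium aldolate 5, and the C4 ketone so created stands ortho to C8a–F, so that on warming O1 adds to C8a (σ-adduct held as the C4 enolate) and LiF is lost. The net event splices C4a and C8a into the acyl–O bond of the four-membered ring O1–C2–C3–C4, a two-atom ring expansion that forms C4–C4a and O1–C8a in one flask. The closest known reaction types are the acyl–oxygen opening of β-lactones by organolithium, phosphonate and enolate anions to β-hydroxy ketones, the intramolecular SNAr of alkoxides on o-fluoroaryl ketones to benzopyranones, and the formal insertion of arynes into the N–acyl bond of β-lactams; only their merger on a β-lactone is new. The single ring closure is an addition–elimination at sp2 C8a, formally 6-endo-trig on the C8a=C4a–C4=O unit. No stereocentre is formed, and C2 stays (R) because the C2–O1 bond is never broken. The step needs acyl rather than alkyl attack on 2 (hard ArLi at −78 °C), a single addition (the bulky 4 and the di-ortho-substituted ketone resist a second one), no LiF loss from 4 before acylation (−78 °C) and ring closure faster than retro-aldol or E1cB decay of 5 (fluoride as the best SNAr leaving group, a six-membered transition state, DMPU to loosen the Li–O pair).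

**Step 3**
Reactants: 6 (R)-2-[(Z)-heptadec-12-en-1-yl]-5,8-dimethoxychroman-4-one
Product: 8 (R)-2-[(Z)-heptadec-12-en-1-yl]-5,8-dihydroxychroman-4-one, via quinone 7 (not isolated)
Conditions: CAN (2.5 equiv), MeCN–H2O, 0 °C; EtOAc extraction; aq Na2S2O4, 25 °C
Reagents that add atoms: water, O
Why: Ce(IV) oxidative demethylation of a 1,4-dimethoxyarene (water adds to the ipso carbons of the arene radical cation and methanol leaves) should give the p-quinone 7 because only C5 and C8 are para to each other, the isolated Z-alkene and C2 are untouched in the cold acidic medium, and dithionite reduction of the quinone then delivers the hydroquinone 8.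

**Compound list**
1 | (Z)-octadec-13-enal | CCCC/C=C\CCCCCCCCCCCC=O | starting material
2 | (R)-4-[(Z)-heptadec-12-en-1-yl]oxetan-2-one | CCCC/C=C\CCCCCCCCCCC[C@@H]1CC(=O)O1 | intermediate
3 | 2-fluoro-1,4-dimethoxybenzene | COc1ccc(OC)c(F)c1 | starting material
4 | (2-fluoro-3,6-dimethoxyphenyl)lithium | [Li]c1c(F)c(OC)ccc1OC | intermediate
5 | lithium (3R,15Z)-1-(2-fluoro-3,6-dimethoxyphenyl)-1-oxoicos-15-en-3-olate | CCCC/C=C\CCCCCCCCCCC[C@@H]([O-])CC(=O)c1c(F)c(OC)ccc1OC.[Li+] | intermediate
6 | (R)-2-[(Z)-heptadec-12-en-1-yl]-5,8-dimethoxychroman-4-one | CCCC/C=C\CCCCCCCCCCC[C@@H]1CC(=O)c2c(OC)ccc(OC)c2O1 | intermediate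
7 | (R)-2-[(Z)-heptadec-12-en-1-yl]-2,3-dihydro-4H-chromene-4,5,8-trione | CCCC/C=C\CCCCCCCCCCC[C@@H]1CC(=O)C2=C(O1)C(=O)C=CC2=O | intermediate
8 | (R)-2-[(Z)-heptadec-12-en-1-yl]-5,8-dihydroxychroman-4-one | CCCC/C=C\CCCCCCCCCCC[C@@H]1CC(=O)c2c(O)ccc(O)c2O1 | target

Total step count: 3. Longest linear sequence: 3 (1 → 2 → 6 → 8).

**Steps most likely to fail**

1. **Step 2.**
   - What may go wrong:
     - retro-aldol cleavage or β-elimination of the aldolate before the C–O bond closes, with loss of material and of enantiopurity;
     - enolisation of the lactone or of the new ketone by the aryllithium;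
     - premature loss of LiF from the aryllithium;
     - base-induced opening and reclosure of the finished pyranone.
   - Fallback: it uses known chemistry, sets out from 2 and comes back to the route at 7. It forms the C–O bond at the quinone oxidation level instead of by SNAr.
   - Commercial 2-bromo-1,4-dimethoxybenzene undergoes Br–Li exchange (n-BuLi, THF, −78 °C) to (2,5-dimethoxyphenyl)lithium F1. This opens 2 at the acyl carbon. A cold quench (AcOH, −78 °C) should give (3R,15Z)-1-(2,5-dimethoxyphenyl)-3-hydroxyicos-15-en-1-one F2.
   - CAN in excess (MeCN–H2O, 0 °C) should give 2-[(3R,15Z)-3-hydroxyicos-15-enoyl]-1,4-benzoquinone F3. In this quinone the ring carbon next to the acyl group is the most electrophilic site.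
   - The side-chain hydroxyl adds there in a 6-endo-trig oxa-Michael addition, which is also the likely biosynthetic closure. Enolisation gives 8, the excess Ce(IV) carries it on to 7, and 7 then meets the dithionite wash of step 3.

2. **Step 1.**
   - What may go wrong: poor facial selectivity or slow turnover because the waxy C18 aldehyde dissolves poorly at −50 °C, and ketene dimerisation outrunning the cycloaddition.
   - Fallback: it sets out from 1 and comes back at 2. It takes the stereocentre from a resolution and the lactone from a carbonylative ring expansion.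
   - Corey–Chaykovsky methylenation of 1 (Me3SI, NaH, DMSO–THF, 0 °C) should give racemic 2-[(Z)-heptadec-12-en-1-yl]oxirane F4.
   - Hydrolytic kinetic resolution follows, with the appropriate antipode of a chiral (salen)Co(III) acetate (0.55 equiv H2O). It should leave (R)-2-[(Z)-heptadec-12-en-1-yl]oxirane F5.
   - Carbonylation with a [Lewis acid]+[Co(CO)4]− catalyst under CO pressure inserts CO into the CH2–O bond, with retention at the stereocentre, to give 2.

3. **Step 3.**
   - What may go wrong: over-oxidation or nitration of the electron-rich ring, attack of Ce(IV) on the alkene, and β-elimination of the hydroxyquinone leaving group at the quinone stage with loss of configuration at C2.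
   - Fallback: it sets out from 2 and comes back at 8. It carries the phenols as acetals, so that the unmasking is a mild acidolysis without any redox step.
   - Commercial 2-fluorobenzene-1,4-diol is protected (MOMCl, i-Pr2NEt, CH2Cl2) as 2-fluoro-1,4-bis(methoxymethoxy)benzene F6.
   - n-BuLi (THF, −78 °C) gives [2-fluoro-3,6-bis(methoxymethoxy)phenyl]lithium F7.
   - Under the protocol of step 2, F7 reacts with 2 by way of lithium (3R,15Z)-1-[2-fluoro-3,6-bis(methoxymethoxy)phenyl]-1-oxoicos-15-en-3-olate F8. The product should be (R)-2-[(Z)-heptadec-12-en-1-yl]-5,8-bis(methoxymethoxy)chroman-4-one F9.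
   - HCl in MeOH at 25 °C then releases 8.

**Further compounds**
F1 | step 2 | (2,5-dimethoxyphenyl)lithium | [Li]c1cc(OC)ccc1OC
F2 | step 2 | (3R,15Z)-1-(2,5-dimethoxyphenyl)-3-hydroxyicos-15-en-1-one | CCCC/C=C\CCCCCCCCCCC[C@@H](O)CC(=O)c1cc(OC)ccc1OC
F3 | step 2 | 2-[(3R,15Z)-3-hydroxyicos-15-enoyl]-1,4-benzoquinone | CCCC/C=C\CCCCCCCCCCC[C@@H](O)CC(=O)C1=CC(=O)C=CC1=O
F4 | step 1 | racemic 2-[(Z)-heptadec-12-en-1-yl]oxirane | CCCC/C=C\CCCCCCCCCCCC1CO1
F5 | step 1 | (R)-2-[(Z)-heptadec-12-en-1-yl]oxirane | CCCC/C=C\CCCCCCCCCCC[C@@H]1CO1
F6 | step 3 | 2-fluoro-1,4-bis(methoxymethoxy)benzene | COCOc1ccc(OCOC)c(F)c1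
F7 | step 3 | [2-fluoro-3,6-bis(methoxymethoxy)phenyl]lithium | [Li]c1c(F)c(OCOC)ccc1OCOC
F8 | step 3 | lithium (3R,15Z)-1-[2-fluoro-3,6-bis(methoxymethoxy)phenyl]-1-oxoicos-15-en-3-olate | CCCC/C=C\CCCCCCCCCCC[C@@H]([O-])CC(=O)c1c(F)c(OCOC)ccc1OCOC.[Li+]
F9 | step 3 | (R)-2-[(Z)-heptadec-12-en-1-yl]-5,8-bis(methoxymethoxy)chroman-4-one | CCCC/C=C\CCCCCCCCCCC[C@@H]1CC(=O)c2c(OCOC)ccc(OCOC)c2O1
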